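The target is the one thing read in these flasks, so the meeting began by asking what a reading of target says about the starting material still present.

| flask | starting material | coupling partner | catalyst | time |
|---|---|---|---|---|
| teal | 0.200 M | 0.500 M | 0.00600 M |  |
| grey | 0.120 M | 0.420 M | 0.00600 M |  |
| violet | 0.200 M | 0.500 M | 0.00900 M |  |
| amber | 0.400 M | 0.500 M | 0.00600 M |  |
| red | 0.200 M | 0.170 M | 0.00600 M | 150 s |

| run | time / s | [target] / M |
|---|---|---|
| teal run | 8.5 | 0.0113 |
| teal run | 26 | 0.0336 |
| teal run | 49 | 0.0627 |
| teal run | 78 | 0.0863 |
| teal run | 110 | 0.1150 |
| teal run | 150 | 0.1380 |
| grey run | 8.5 | 0.0064 |
| grey run | 26 | 0.0242 |
| grey run | 49 | 0.0380 |
| grey run | 78 | 0.0541 |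
| grey run | 110 | 0.0714 |
| grey run | 150 | 0.0867 |
| violet run | 8.5 | 0.0129 |
| violet run | 26 | 0.0514 |
| violet run | 49 | 0.0854 |
| violet run | 78 | 0.1171 |
| violet run | 110 | 0.1524 |
| violet run | 150 | 0.1707 |
| amber run | 8.5 | 0.0220 |
| amber run | 26 | 0.0562 |
| amber run | 49 | 0.1094 |
| amber run | 78 | 0.1604 |
| amber run | 110 | 0.2111 |
| amber run | 150 | 0.2654 |

(each reading ± 0.002 M)

- Overall: starting material + coupling partner -> target, with catalyst as catalyst.
- Constant volume, constant temperature.
- The analysis sees a species whether free or bound.
- "The second partner" is coupling partner.
- An order is taken over about fifteen percent of the charge, up and down.

- reaction order in [starting material] at the outset, round the charge of the teal run, defined at two percent of the starting material turned into target (one fixed amount of target, the same in the runs compared)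
- reaction order in [coupling partner] at the outset, round the charge of the teal run, defined at two percent of the starting material turned into target
- the grey run starts with 0.0800 M less of starting material and of coupling partner than the teal run, and with no target. Compared where both hold the same amount of starting material, once fifteen percent of what the grey run was charged with has turned into target, is the grey run faster, slower or alike (within a tenth)?
- target in the red run at 150 s, as a share of the starting material charged
- which of these the readings show (the product binds the substrate / an uncatalysed path runs beside / a little impurity takes part of the catalyst at once / the second partner ties up the catalyst / the second partner pairs with itself)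

The kineticist proposed a simple picture. Suppose that each second the same share of the remaining starting material reacts. The share left then falls exponentially, like a radioactive sample, and a single reading gives that share per second: minus the natural logarithm of the share left, divided by the time. The teal run at 26 s leaves 83.2% of its starting material, which gives 0.00707 s⁻¹. She named this k, the outset pseudo-first-order constant of the teal charge, and noted that it carries the scatter of that reading.

The process chemist objected that k may not stay put. The teal reading at 150 s gives 0.00781 s⁻¹, which is higher than k, although coupling partner has been consumed by then. The kineticist accepted this and read it as a hint that coupling partner holds the reaction back.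

The meeting then turned to the red run. The process chemist pointed out that it is charged with less coupling partner than starting material, so coupling partner is the limiting reagent there and the target can reach at most 85.0% of the starting material. The lower charge of coupling partner argues for a larger k, while the approach to that ceiling argues for a smaller one. The kineticist, as her own judgement, let the two cancel and kept k unchanged. Over 150 s this gives 65.4%, which stays under the ceiling.

The forecaster then reported by a different route: order 0.8 in starting material, −0.1 in coupling partner, grey and teal alike, and 66% for the red run, a little above the kineticist's figure. On the mechanism it chose the second partner ties up the catalyst, in its words “the partner ties up catalyst”.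

    catalyst + starting material → catalyst-substrate complex (2.570 L mol⁻¹ s⁻¹)
    catalyst-substrate complex + coupling partner → target + catalyst (3.580 L mol⁻¹ s⁻¹)
    catalyst + coupling partner ⇌ idle catalyst-reagent complex, settled at all times (1.810 L mol⁻¹)

The red run gives 64.8% at 150 s, against the 65.4% that k gave. The orders at the outset are 0.88 in starting material and −0.27 in coupling partner, the latter lower than the forecast's −0.1; grey and teal come out alike, and the readings show that the second partner ties up the catalyst. With the apparent order in catalyst early in the teal run at 0.99, k is multiplied by the violet run's catalyst ratio, 1.50. Leaving 75.0% of the violet charge then takes minus the natural logarithm of that share divided by the scaled k, which gives 27.1 s, and the violet run reached a quarter at 26.9 s.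

The data were generated by integration with made-up constants; scatter was added.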